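**Retrosynthetic overview**

- The route rests on one feature of the flavone: the C4 carbonyl carbon of ring C (the pyranone) lies between C4a of ring A and the C3=C2 unit that carries ring B, and O1 sits on C8a, ortho to C4a. Ring C is therefore cut at C4a–C4, C4–C3 and O1–C2, which gives a ring A 2-iodophenol, carbon monoxide and a ring B arylacetylene.
- The ring A iodophenol comes from 5-methoxyresorcinol. A MOM-directed lithiation, borylation and oxidation puts in the C8 oxygen. A second directed lithiation puts exactly one iodine at C4a. After MOM removal, the hydroxyl remote from iodine (the future O7) is benzylated.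
- The ring B alkyne comes from methyl 3,5-dihydroxy-4-methoxybenzoate by benzylation, reduction, oxidation and Ohira–Bestmann homologation.
- Rings A and B are bought as benzenes. Ring C is the only ring formed (step 11), and hydrogenolysis of the three benzyl ethers ends the route.

Key step: step 11

Remark: flavone numbering is used (O1, C2, C3, C4, C4a, C5 to C8, C8a); ring A is the benzo ring, ring C the pyranone and ring B the 2-aryl group. The target has no stereocentre, so no stereocontrol is needed.

**Route**

Step 1
Reactants: 1 5-methoxyresorcinol (5-methoxybenzene-1,3-diol)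
Product: 2 1-methoxy-3,5-bis(methoxymethoxy)benzene
Conditions: MOMCl (2.5 equiv), i-Pr2NEt (3 equiv), CH2Cl2, 0 °C to rt
Reagents that add atoms: chloromethyl methyl ether, COCCl
Why: O-alkylation of both phenols with the chloromethyl ether (Williamson-type acetal formation) should be clean and installs the two groups that direct the next lithiation.

Step 2
Reactants: 2 1-methoxy-3,5-bis(methoxymethoxy)benzene
Product: 5 4-methoxy-2,6-bis(methoxymethoxy)phenol, via aryllithium 3 (not isolated), via lithium aryltrimethoxyborate 4 (not isolated)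
Conditions: n-BuLi (1.2 equiv), THF, 0 °C; B(OMe)3, −78 °C to rt; 30% H2O2, aq NaOH, 0 °C; then aq NH4Cl
Reagents that add atoms: hydrogen peroxide, OO; n-butyllithium, [Li]CCCC, and trimethyl borate, COB(OC)OC (atoms of these two stay only in intermediates 3 and 4)
Why: Directed ortho-metalation should occur at the ring carbon between the two OMOM groups (doubly coordinated and most acidic), and borylation followed by peroxide oxidation (1,2-aryl shift from boron to oxygen) turns that C–Li bond into the C–OH of the future C8 oxygen.

Step 3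
Reactants: 5 4-methoxy-2,6-bis(methoxymethoxy)phenol
Product: 6 2,5-dimethoxy-1,3-bis(methoxymethoxy)benzene
Conditions: MeI, K2CO3, DMF, rt to 40 °C
Reagents that add atoms: iodomethane, CI
Why: Williamson O-methylation of the only free phenol; the acetals are stable to carbonate base.

Step 4
Reactants: 6 2,5-dimethoxy-1,3-bis(methoxymethoxy)benzene
Product: 8 2-iodo-1,4-dimethoxy-3,5-bis(methoxymethoxy)benzene, via aryllithium 7 (not isolated)
Conditions: n-BuLi (1.1 equiv), THF, 0 °C; I2, −78 °C to rt
Reagents that add atoms: iodine, II; n-butyllithium, [Li]CCCC (lithium stays only in intermediate 7)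
Why: Directed ortho-metalation: the two remaining ring C–H bonds of 6 are equivalent and each is flanked by OMOM and OMe, so one equivalent of base should give a single aryllithium whose iodinolysis installs exactly one iodine, at the future C4a next to the future O1.

Step 5
Reactants: 8 2-iodo-1,4-dimethoxy-3,5-bis(methoxymethoxy)benzene
Product: 9 4-iodo-2,5-dimethoxybenzene-1,3-diol
Conditions: HCl (2 M in MeOH), rt
Reagents that add atoms: none
Why: Acid-catalysed methanolysis of the two aryl MOM acetals (the oxocarbenium ion is trapped by methanol) should free both phenols while leaving the methyl ethers and, at room temperature, the aryl iodide untouched.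

Step 6
Reactants: 9 4-iodo-2,5-dimethoxybenzene-1,3-diol; 10 benzyl bromide
Product: 12 3-(benzyloxy)-6-iodo-2,5-dimethoxyphenol, via disodium diolate 11 (not isolated)
Conditions: NaH (2.2 equiv), DMF, 0 °C; BnBr (1.0 equiv), −20 to 0 °C; then aq NH4Cl
Reagents that add atoms: benzyl bromide (10), BrCc1ccccc1; sodium hydride, [Na+].[H-] (sodium stays only in intermediate 11)
Why: Williamson etherification of bis-phenoxide 11 with one equivalent of 10 should take place at the oxide that is para to iodine and has only OMe and H as neighbours, because it is both the more basic and the less hindered one, whereas the other oxide is wedged between iodine and OMe and attenuated by the ortho halogen (the same preference is known for alkylation of 4-haloresorcinols at the hydroxyl remote from halogen).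

Step 7
Reactants: 13 methyl 3,5-dihydroxy-4-methoxybenzoate; 10 benzyl bromide
Product: 14 methyl 3,5-bis(benzyloxy)-4-methoxybenzoate
Conditions: BnBr (2.3 equiv), K2CO3, DMF, 60 °C
Reagents that add atoms: benzyl bromide (10), BrCc1ccccc1
Why: Double Williamson etherification of the two equivalent phenols; the methyl ester is stable to carbonate in DMF.

Step 8
Reactants: 14 methyl 3,5-bis(benzyloxy)-4-methoxybenzoate
Product: 15 [3,5-bis(benzyloxy)-4-methoxyphenyl]methanol
Conditions: LiAlH4, THF, 0 °C to rt
Reagents that add atoms: none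
Why: Hydride reduction of the aryl ester to the primary benzylic alcohol; aryl ethers are inert to the hydride.

Step 9
Reactants: 15 [3,5-bis(benzyloxy)-4-methoxyphenyl]methanol
Product: 16 3,5-bis(benzyloxy)-4-methoxybenzaldehyde
Conditions: activated MnO2 (excess), CH2Cl2, rt
Reagents that add atoms: none
Why: Manganese dioxide oxidises benzylic alcohols selectively to aldehydes without over-oxidation to the acid.

Step 10
Reactants: 16 3,5-bis(benzyloxy)-4-methoxybenzaldehyde
Product: 17 1,3-bis(benzyloxy)-5-ethynyl-2-methoxybenzene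
Conditions: dimethyl (1-diazo-2-oxopropyl)phosphonate, K2CO3, MeOH/THF, rt
Reagents that add atoms: dimethyl (1-diazo-2-oxopropyl)phosphonate, CC(=O)C(=[N+]=[N-])P(=O)(OC)OC
Why: Ohira–Bestmann homologation: methanolysis of the acetyl group gives the diazomethylphosphonate anion, which olefinates the non-enolisable aldehyde, and loss of dinitrogen with a 1,2-hydrogen shift delivers the terminal alkyne under base mild enough for the benzyl ethers.

Step 11
Reactants: 12 3-(benzyloxy)-6-iodo-2,5-dimethoxyphenol; 17 1,3-bis(benzyloxy)-5-ethynyl-2-methoxybenzene; 18 carbon monoxide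
Product: 21 7-(benzyloxy)-2-[3,5-bis(benzyloxy)-4-methoxyphenyl]-5,8-dimethoxy-4H-chromen-4-one, via hydroxyaryl ynone 19 (not isolated), via enaminone 20 (not isolated)
Conditions: PdCl2(dppf) (5 mol %), 17 (1.3 equiv), Et2NH (4 equiv), DMF, CO (5 bar), 90 °C, no copper co-catalyst
Reagents that add atoms: carbon monoxide (18), [C-]#[O+]; diethylamine, CCNCC (its atoms stay only in intermediate 20)
Why: Zerovalent palladium, formed from the divalent palladium precatalyst and the amine, adds oxidatively to the C4a–I bond of 12, CO inserts to give the aroylpalladium iodide, and amine-assisted alkynylation with 17 followed by reductive elimination forms C4a–C4 and C4–C3 in ynone 19. Diethylamine then adds to the ynone to give enaminone 20, whose amine-bearing carbon (the future C2) is attacked by the O1 hydroxyl with loss of the amine, so that ring C closes in a 6-endo mode (6-endo-dig with respect to 19) and O1–C2 is formed. The closest known reaction type is the palladium-catalysed carbonylative Sonogashira annulation of 2-iodophenols with terminal arylacetylenes in a secondary amine. No stereocentre is created. The step needs carbonylative and not direct alkynylation (which would lead to a 2-arylbenzofuran) and 6-endo and not 5-exo closure (which would give the aurone); the copper-free medium, the CO pressure and the electron-rich, readily migrating aryl group favour insertion, and the amine relay through 20 puts the leaving group on C2 so that only the pyranone can form. Only the hydroxyl ortho to the new ketone is free in 12, the other ring oxygen being benzylated, so the 5-OMe, 7-OBn, 8-OMe pattern set by the position of iodine is carried over unchanged.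

Step 12
Reactants: 21 7-(benzyloxy)-2-[3,5-bis(benzyloxy)-4-methoxyphenyl]-5,8-dimethoxy-4H-chromen-4-one
Product: 22 7-hydroxy-2-(3,5-dihydroxy-4-methoxyphenyl)-5,8-dimethoxy-4H-chromen-4-one (CNP0218554.0)
Conditions: H2 (1 atm), 10% Pd/C, THF/MeOH, rt, stopped when 21 is consumed
Reagents that add atoms: none
Why: Catalytic hydrogenolysis should cleave the three benzylic C–O bonds while the aryl methyl ethers and, at one atmosphere and room temperature, the conjugated C2=C3 bond of the chromone are left alone.

**Compound list**

1 | 5-methoxyresorcinol (5-methoxybenzene-1,3-diol) | COc1cc(O)cc(O)c1 | starting material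
2 | 1-methoxy-3,5-bis(methoxymethoxy)benzene | COCOc1cc(OC)cc(OCOC)c1 | intermediate
3 | [4-methoxy-2,6-bis(methoxymethoxy)phenyl]lithium | [Li]c1c(OCOC)cc(OC)cc1OCOC | intermediate (not isolated)
4 | lithium trimethoxy[4-methoxy-2,6-bis(methoxymethoxy)phenyl]borate | [Li+].CO[B-](OC)(OC)c1c(OCOC)cc(OC)cc1OCOC | intermediate (not isolated)
5 | 4-methoxy-2,6-bis(methoxymethoxy)phenol | COCOc1cc(OC)cc(OCOC)c1O | intermediate
6 | 2,5-dimethoxy-1,3-bis(methoxymethoxy)benzene | COCOc1cc(OC)cc(OCOC)c1OC | intermediate
7 | [3,6-dimethoxy-2,4-bis(methoxymethoxy)phenyl]lithium | [Li]c1c(OC)cc(OCOC)c(OC)c1OCOC | intermediate (not isolated)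
8 | 2-iodo-1,4-dimethoxy-3,5-bis(methoxymethoxy)benzene | COCOc1cc(OC)c(I)c(OCOC)c1OC | intermediate
9 | 4-iodo-2,5-dimethoxybenzene-1,3-diol | COc1cc(O)c(OC)c(O)c1I | intermediate
10 | benzyl bromide | BrCc1ccccc1 | starting material
11 | disodium 4-iodo-2,5-dimethoxybenzene-1,3-diolate | [Na+].[Na+].COc1cc([O-])c(OC)c([O-])c1I | intermediate (not isolated)
12 | 3-(benzyloxy)-6-iodo-2,5-dimethoxyphenol | COc1cc(OCc2ccccc2)c(OC)c(O)c1I | intermediate
13 | methyl 3,5-dihydroxy-4-methoxybenzoate | COC(=O)c1cc(O)c(OC)c(O)c1 | starting material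
14 | methyl 3,5-bis(benzyloxy)-4-methoxybenzoate | COC(=O)c1cc(OCc2ccccc2)c(OC)c(OCc2ccccc2)c1 | intermediate
15 | [3,5-bis(benzyloxy)-4-methoxyphenyl]methanol | COc1c(OCc2ccccc2)cc(CO)cc1OCc1ccccc1 | intermediate
16 | 3,5-bis(benzyloxy)-4-methoxybenzaldehyde | COc1c(OCc2ccccc2)cc(C=O)cc1OCc1ccccc1 | intermediate
17 | 1,3-bis(benzyloxy)-5-ethynyl-2-methoxybenzene | C#Cc1cc(OCc2ccccc2)c(OC)c(OCc2ccccc2)c1 | intermediate
18 | carbon monoxide | [C-]#[O+] | starting material
19 | 1-[4-(benzyloxy)-2-hydroxy-3,6-dimethoxyphenyl]-3-[3,5-bis(benzyloxy)-4-methoxyphenyl]prop-2-yn-1-one | COc1cc(OCc2ccccc2)c(OC)c(O)c1C(=O)C#Cc1cc(OCc2ccccc2)c(OC)c(OCc2ccccc2)c1 | intermediate (not isolated)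
20 | (E)-1-[4-(benzyloxy)-2-hydroxy-3,6-dimethoxyphenyl]-3-[3,5-bis(benzyloxy)-4-methoxyphenyl]-3-(diethylamino)prop-2-en-1-one (drawn as the E isomer; the geometry has no bearing on the ring closure) | CCN(CC)/C(=C/C(=O)c1c(O)c(OC)c(OCc2ccccc2)cc1OC)c1cc(OCc2ccccc2)c(OC)c(OCc2ccccc2)c1 | intermediate (not isolated)
21 | 7-(benzyloxy)-2-[3,5-bis(benzyloxy)-4-methoxyphenyl]-5,8-dimethoxy-4H-chromen-4-one | COc1cc(OCc2ccccc2)c(OC)c2oc(-c3cc(OCc4ccccc4)c(OC)c(OCc4ccccc4)c3)cc(=O)c12 | intermediate
22 | 7-hydroxy-2-(3,5-dihydroxy-4-methoxyphenyl)-5,8-dimethoxy-4H-chromen-4-one | COc1c(O)cc(-c2cc(=O)c3c(OC)cc(O)c(OC)c3o2)cc1O | target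

**Step count**

Total: 12 steps. Longest linear sequence: 8 steps (steps 1 to 6, 11 and 12, from 5-methoxyresorcinol); the alkyne branch has 4 steps (7 to 10).

**Steps most likely to fail, with fallbacks**

Step 11. The aroylpalladium intermediate may be intercepted by diethylamine (amide formation), direct alkynylation without CO uptake may lead on to a benzofuran, or oxidative addition at the doubly ortho-substituted, electron-rich C–I bond may be slow. The fallback builds the ketone by organometallic addition instead of carbonylation. It sets out from 12 and 17 and comes back to the route at 19, which is then closed to 21.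
- Phenol 12 is protected (NaH, MOMCl, DMF) as 1-(benzyloxy)-4-iodo-2,5-dimethoxy-3-(methoxymethoxy)benzene F1.
- Iodine–magnesium exchange of F1 (i-PrMgCl·LiCl, THF, −20 to 0 °C) gives [4-(benzyloxy)-3,6-dimethoxy-2-(methoxymethoxy)phenyl]magnesium chloride F2.
- Alkyne 17 is deprotonated (n-BuLi, THF, −78 °C) to {[3,5-bis(benzyloxy)-4-methoxyphenyl]ethynyl}lithium F3, which is acylated with N-methoxy-N-methylcarbamoyl chloride to 3-[3,5-bis(benzyloxy)-4-methoxyphenyl]-N-methoxy-N-methylprop-2-ynamide F4.
- Addition of F2 to F4 (THF, 0 °C, cold acidic quench) should give 1-[4-(benzyloxy)-3,6-dimethoxy-2-(methoxymethoxy)phenyl]-3-[3,5-bis(benzyloxy)-4-methoxyphenyl]prop-2-yn-1-one F5.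
- HCl in MeOH removes the MOM group to give 19, and Et2NH in EtOH at 60 °C closes it through 20 to 21.

Step 6. The two phenoxide oxygens may not be told apart well enough, or the second oxygen may also be alkylated. The fallback removes the need for any selection between the hydroxyls and lets the position of iodine alone decide which oxygen enters ring C. It sets out from 9 and comes back to the route at 22.
- Diol 9 is acetylated on both oxygens (Ac2O, pyridine) to 4-iodo-2,5-dimethoxy-1,3-phenylene diacetate F6.
- F6, 17 and 18 are combined under the carbonylative annulation conditions with Et2NH and DBU in DMF (PdCl2(PPh3)2, dppp). The acetates are cleaved by the amine in the flask and only the hydroxyl ortho to the new ketone can cyclise, which should give 2-[3,5-bis(benzyloxy)-4-methoxyphenyl]-7-hydroxy-5,8-dimethoxy-4H-chromen-4-one F7.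
- Hydrogenolysis of F7 as in step 12 gives 22.

Step 2. Butyllithium may remove a ring proton between OMOM and OMe instead of the one between the two OMOM groups, which would place the new oxygen on the wrong carbon. The fallback takes the ring A oxygen pattern from the gallate series, where it is already fixed, and uses no aryllithium. It sets out from 16 and comes back to the route at 9, so steps 1 to 5 are not needed.
- Baeyer–Villiger oxidation of 16 (mCPBA, NaHCO3, CH2Cl2) gives 3,5-bis(benzyloxy)-4-methoxyphenyl formate F8.
- Methanolysis (K2CO3, MeOH) gives 3,5-bis(benzyloxy)-4-methoxyphenol F9.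
- Methylation (MeI, K2CO3, DMF) gives 1,3-bis(benzyloxy)-2,5-dimethoxybenzene F10.
- Hydrogenolysis (H2, Pd/C) gives 2,5-dimethoxybenzene-1,3-diol F11, whose two ring C–H bonds are equivalent.
- Electrophilic mono-iodination (I2, 1.0 equiv, NaHCO3, THF/H2O, 0 °C) then gives 9.

**Further compounds**

F1 | step 11 | 1-(benzyloxy)-4-iodo-2,5-dimethoxy-3-(methoxymethoxy)benzene | COCOc1c(I)c(OC)cc(OCc2ccccc2)c1OC
F2 | step 11 | [4-(benzyloxy)-3,6-dimethoxy-2-(methoxymethoxy)phenyl]magnesium chloride | COCOc1c([Mg]Cl)c(OC)cc(OCc2ccccc2)c1OC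
F3 | step 11 | {[3,5-bis(benzyloxy)-4-methoxyphenyl]ethynyl}lithium | [Li]C#Cc1cc(OCc2ccccc2)c(OC)c(OCc2ccccc2)c1
F4 | step 11 | 3-[3,5-bis(benzyloxy)-4-methoxyphenyl]-N-methoxy-N-methylprop-2-ynamide | CON(C)C(=O)C#Cc1cc(OCc2ccccc2)c(OC)c(OCc2ccccc2)c1
F5 | step 11 | 1-[4-(benzyloxy)-3,6-dimethoxy-2-(methoxymethoxy)phenyl]-3-[3,5-bis(benzyloxy)-4-methoxyphenyl]prop-2-yn-1-one | COCOc1c(C(=O)C#Cc2cc(OCc3ccccc3)c(OC)c(OCc3ccccc3)c2)c(OC)cc(OCc2ccccc2)c1OC
F6 | step 6 | 4-iodo-2,5-dimethoxy-1,3-phenylene diacetate | COc1cc(OC(C)=O)c(OC)c(OC(C)=O)c1I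
F7 | step 6 | 2-[3,5-bis(benzyloxy)-4-methoxyphenyl]-7-hydroxy-5,8-dimethoxy-4H-chromen-4-one | COc1cc(O)c(OC)c2oc(-c3cc(OCc4ccccc4)c(OC)c(OCc4ccccc4)c3)cc(=O)c12
F8 | step 2 | 3,5-bis(benzyloxy)-4-methoxyphenyl formate | COc1c(OCc2ccccc2)cc(OC=O)cc1OCc1ccccc1
F9 | step 2 | 3,5-bis(benzyloxy)-4-methoxyphenol | COc1c(OCc2ccccc2)cc(O)cc1OCc1ccccc1
F10 | step 2 | 1,3-bis(benzyloxy)-2,5-dimethoxybenzene | COc1cc(OCc2ccccc2)c(OC)c(OCc2ccccc2)c1
F11 | step 2 | 2,5-dimethoxybenzene-1,3-diol | COc1cc(O)c(OC)c(O)c1
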